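**Strategy.** Ring A is disconnected at the lavandulyl-bearing carbon C3 and its oxygenated neighbour C4. C3 lies between two oxygen-bearing carbons (C2 and C4), the pattern formed when a carboxylate adds to a 3-alkoxy aryne and the carbanion next to the alkoxy group then captures the acyl group. Fluoride-triggered aryne formation from an ortho-silylaryl triflate (made from 5-methoxyresorcinol, one oxygen kept as a methoxymethyl ether) in the presence of the cesium salt of (R)-lavandulic acid should form the C4–O bond and the C3–acyl bond in one operation and bring in the stereocentre intact. Carbonyl removal, directed metalation/acylation with a cinnamic Weinreb amide and acid deprotection complete the chalcone.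

Key step: step 8

Remarks on the chemistry:
- Ring A numbering: C1 acyl carbon, C2 OH, C3 lavandulyl, C4 OH, C5 H, C6 OMe. Ring B is the 2,4-dihydroxyphenyl ring.
- The side-chain stereocentre keeps one spatial arrangement from 16 to 32. Its descriptor is R while the neighbouring carbon is a carbonyl carbon (16–23) and becomes S by the priority rules once that carbon is CH or CH2 (24–26, 30–32). The target SMILES corresponds to S.
- The acid enters the key step as its dried cesium salt 19, because a free carboxylic proton would quench the aryl anion and stop at the aryl ester.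
- Abbreviations: MOMCl = chloromethyl methyl ether; TBS = tert-butyldimethylsilyl.

Step 1
Reactants: 1 5-methoxyresorcinol
Product: 2 3-methoxy-5-(methoxymethoxy)phenol
Conditions: NaH (1.0 equiv), DMF, 0 °C; MOMCl (1.0 equiv), 0 °C → rt; chromatography, recovered 1 recycled
Reagents that add atoms: chloromethyl methyl ether, COCCl
Why: Williamson-type O-alkylation of the monosodium phenoxide with one equivalent of the chloromethyl ether should give the mono-acetal as the main component of a statistical mixture, from which unreacted diol and the bis-acetal are separated.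

Step 2
Reactants: 2 3-methoxy-5-(methoxymethoxy)phenol
Product: 3 3-methoxy-5-(methoxymethoxy)phenyl N-isopropylcarbamate
Conditions: i-PrNCO (1.5 equiv), Et3N (0.2 equiv), CH2Cl2, rt
Reagents that add atoms: isopropyl isocyanate, CC(C)N=C=O
Why: Amine-catalysed addition of the phenol to the isocyanate (carbamoylation) should give the secondary carbamate, which serves as the directing group for the next step and as a phenol mask removable without acid.

Step 3
Reactants: 3 3-methoxy-5-(methoxymethoxy)phenyl N-isopropylcarbamate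
Product: 7 5-methoxy-3-(methoxymethoxy)-2-(trimethylsilyl)phenyl N-isopropylcarbamate, via N-TBS carbamate 4 (not isolated), via ortho-lithiated N-TBS carbamate 5 (not isolated), via C-silylated N-TBS carbamate 6 (not isolated)
Conditions: TBSOTf (1.05 equiv), TMEDA (1.1 equiv), Et2O, 0 °C, 15 min; TMEDA (2 equiv), n-BuLi (2.1 equiv), −78 °C, 1 h; TMSCl (3 equiv), −78 °C → rt; cold aq. NaHSO4 work-up
Reagents that add atoms: chlorotrimethylsilane, C[Si](C)(C)Cl
Why: Directed ortho-metalation, in which N-silylation masks the acidic N–H, the carbamate (strongest director on the ring) and the chelating methoxymethoxy group should steer n-BuLi to the carbon they flank in preference to the carbamate/methoxy-flanked one, chlorotrimethylsilane traps the aryllithium, and the N–Si bond is hydrolysed on work-up.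

Step 4
Reactants: 7 5-methoxy-3-(methoxymethoxy)-2-(trimethylsilyl)phenyl N-isopropylcarbamate
Product: 9 5-methoxy-3-(methoxymethoxy)-2-(trimethylsilyl)phenyl trifluoromethanesulfonate, via 2-silylphenoxide 8 (not isolated)
Conditions: DBU (1.5 equiv), Et2NH (1.2 equiv), MeCN, 40 °C; then PhNTf2 (1.5 equiv), rt
Reagents that add atoms: N-phenylbis(trifluoromethanesulfonimide), O=S(=O)(N(c1ccccc1)S(=O)(=O)C(F)(F)F)C(F)(F)F
Why: DBU deprotonates the carbamate N–H, E1cB loss of isopropyl isocyanate (scavenged by diethylamine as a urea) unmasks the phenoxide, and the same flask then O-sulfonylates it with the triflimide (one-pot carbamate cleavage and triflation), so the acid-sensitive aryl–silicon bond and the acetal never meet protic acid.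

Step 5
Reactants: 10 3-methylbut-2-enoic acid; 11 (R)-4-benzyloxazolidin-2-one
Product: 13 (R)-4-benzyl-3-(3-methylbut-2-enoyl)oxazolidin-2-one, via pivalic mixed anhydride 12 (not isolated)
Conditions: PivCl (1.05 equiv), Et3N (2.5 equiv), THF, −20 °C; LiCl (1.1 equiv), 11 (0.95 equiv), −20 °C → rt
Reagents that add atoms: none
Why: N-acylation of the oxazolidinone through the pivalic mixed anhydride, promoted by LiCl, is the standard mild way to attach an enoyl group to this auxiliary, attack occurring at the less hindered carbonyl of the anhydride.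

Step 6
Reactants: 13 (R)-4-benzyl-3-(3-methylbut-2-enoyl)oxazolidin-2-one; 14 prenyl bromide (1-bromo-3-methylbut-2-ene)
Product: 16 (R)-4-benzyl-3-[(2R)-5-methyl-2-(prop-1-en-2-yl)hex-4-enoyl]oxazolidin-2-one, via sodium Z-dienolate 15 (not isolated)
Conditions: NaN(SiMe3)2 (1.1 equiv), THF, −78 °C; 14 (2 equiv), −78 → −40 °C
Reagents that add atoms: none
Why: Evans alkylation in its deconjugative form, in which γ-deprotonation gives the chelated Z-dienolate that should react at its α-carbon with the allylic bromide on the face opposite the benzyl group, so that the (R)-auxiliary sets the (2R) centre while the double bond moves out of conjugation to become the isopropenyl group.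

Step 7
Reactants: 16 (R)-4-benzyl-3-[(2R)-5-methyl-2-(prop-1-en-2-yl)hex-4-enoyl]oxazolidin-2-one
Product: 18 (R)-lavandulic acid [(2R)-5-methyl-2-(prop-1-en-2-yl)hex-4-enoic acid], via lithium percarboxylate 17 (not isolated)
Conditions: LiOH·H2O (2 equiv), 30% H2O2 (4 equiv), THF/H2O 3:1, 0 °C; aq. Na2SO3; then 1 M HCl to pH 3
Reagents that add atoms: hydrogen peroxide, OO
Why: Hydroperoxide attacks the exocyclic imide carbonyl selectively (standard LiOOH auxiliary cleavage), sulfite reduces the percarboxylate before acidification, and the cold, weakly basic medium should leave the α-stereocentre and the β,γ-alkene untouched.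

Step 8
Reactants: 9 5-methoxy-3-(methoxymethoxy)-2-(trimethylsilyl)phenyl trifluoromethanesulfonate; 18 (R)-lavandulic acid
Product: 22 (2R)-1-[2-hydroxy-4-methoxy-6-(methoxymethoxy)phenyl]-5-methyl-2-(prop-1-en-2-yl)hex-4-en-1-one, via cesium carboxylate 19 (not isolated), via aryne 20 (not isolated), via ortho-cesioaryl ester 21 (not isolated)
Conditions: 18, Cs2CO3 (0.5 equiv), MeOH, rt, evaporate, dry (PhMe azeotrope, vacuum); then 9 (1.4 equiv), CsF (3 equiv), 18-crown-6 (3 equiv), THF, 0 °C → rt; aq. NH4Cl
Reagents that add atoms: none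
Why: Fluoride strips the trimethylsilyl group of 9 and triflate departs to give aryne 20; the carboxylate oxygen of 19 then attacks the aryne terminus that is not next to the acetal-bearing carbon, because the σ-withdrawing oxygen substituent distorts the triple bond so that this terminus is the more electrophilic and the negative charge develops beside oxygen. The aryl anion 21, held between the acetal oxygen and the new ester, attacks the ester carbonyl through a four-membered transition state and the acyl group moves from oxygen to carbon, so the ring A C4–O bond and the bond from C3 to the future benzylic carbon form in one flask and the product rests as an ortho-ketophenoxide. The closest known reaction type is the insertion of arynes into the C–O bond of carboxylic acids to give ortho-hydroxyaryl ketones, an aryne counterpart of the anionic Fries 1,3-acyl shift. No ring is closed and no stereocentre is created; the existing (R) centre must survive, which is addressed by the preformed cesium carboxylate (no acidic proton to intercept 21, and a partner that cannot enolise), by a crown-ether-solubilised fluoride that allows 0 °C to room temperature, and by the product being held as a chelated phenoxide whose carbonyl activates the α-hydrogen only weakly. The required regiochemistry (oxygen on C4, carbon on C3) is secured by the alkoxy group adjacent to the triple bond, the methoxy group being too remote to compete.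

Step 9
Reactants: 22 (2R)-1-[2-hydroxy-4-methoxy-6-(methoxymethoxy)phenyl]-5-methyl-2-(prop-1-en-2-yl)hex-4-en-1-one
Product: 25 5-methoxy-3-(methoxymethoxy)-2-[(2S)-5-methyl-2-(prop-1-en-2-yl)hex-4-en-1-yl]phenol, via ethyl carbonate 23 (not isolated), via ortho-quinone methide 24 (not isolated)
Conditions: ClCO2Et (1.2 equiv), Et3N (1.3 equiv), THF, 0 °C, 30 min; filter; NaBH4 (4 equiv), THF/H2O, 0 °C → rt
Reagents that add atoms: none
Why: O-ethoxycarbonylation followed by borohydride is the known deoxygenation of ortho-hydroxyaryl ketones, in which hydride addition gives a benzylic alkoxide that takes over the carbonate, the phenoxide expels ethyl carbonate to form an ortho-quinone methide, and a second hydride adds to its exocyclic carbon, none of which touches the neighbouring stereocentre, the alkenes or the acetal.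

Step 10
Reactants: 25 5-methoxy-3-(methoxymethoxy)-2-[(2S)-5-methyl-2-(prop-1-en-2-yl)hex-4-en-1-yl]phenol
Product: 26 5-methoxy-1,3-bis(methoxymethoxy)-2-[(2S)-5-methyl-2-(prop-1-en-2-yl)hex-4-en-1-yl]benzene
Conditions: NaH (1.3 equiv), DMF, 0 °C; MOMCl (1.3 equiv), 0 °C → rt
Reagents that add atoms: chloromethyl methyl ether, COCCl
Why: Williamson-type alkylation of the sodium phenoxide installs the second acetal and gives a symmetrical pattern of directing groups for the later metalation.

Step 11
Reactants: 27 2,4-dihydroxybenzaldehyde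
Product: 28 2,4-bis(methoxymethoxy)benzaldehyde
Conditions: NaH (2.5 equiv), DMF, 0 °C; MOMCl (2.5 equiv), 0 °C → rt
Reagents that add atoms: chloromethyl methyl ether, COCCl
Why: Double Williamson-type alkylation with excess base and chloromethyl ether protects both phenols, including the hydrogen-bonded ortho one, as acetals that will leave together with those of ring A.

Step 12
Reactants: 28 2,4-bis(methoxymethoxy)benzaldehyde
Product: 29 (E)-3-[2,4-bis(methoxymethoxy)phenyl]-N-methoxy-N-methylprop-2-enamide
Conditions: (EtO)2P(O)CH2C(O)N(OMe)Me (1.2 equiv), NaH (1.2 equiv), THF, 0 °C → rt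
Reagents that add atoms: diethyl [2-[methoxy(methyl)amino]-2-oxoethyl]phosphonate, CCOP(=O)(CC(=O)N(C)OC)OCC
Why: Horner–Wadsworth–Emmons olefination with the stabilised phosphonate anion should give the E-configured cinnamic N-methoxy-N-methylamide in one step from the aldehyde.

Step 13
Reactants: 26 5-methoxy-1,3-bis(methoxymethoxy)-2-[(2S)-5-methyl-2-(prop-1-en-2-yl)hex-4-en-1-yl]benzene; 29 (E)-3-[2,4-bis(methoxymethoxy)phenyl]-N-methoxy-N-methylprop-2-enamide
Product: 31 (E)-3-[2,4-bis(methoxymethoxy)phenyl]-1-[6-methoxy-2,4-bis(methoxymethoxy)-3-[(2S)-5-methyl-2-(prop-1-en-2-yl)hex-4-en-1-yl]phenyl]prop-2-en-1-one, via aryllithium 30 (not isolated)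
Conditions: 26, n-BuLi (1.1 equiv), TMEDA (1.1 equiv), THF, 0 °C, 1 h; 29 (1.3 equiv), −78 → 0 °C; aq. NH4Cl
Reagents that add atoms: none
Why: Directed ortho-metalation at one of the two equivalent ring positions flanked by a methoxymethoxy and the methoxy group, followed by Weinreb ketone synthesis, in which the aryllithium adds 1,2 to the amide and the chelated tetrahedral adduct persists until work-up, should give the E-enone without over-addition.

Step 14
Reactants: 31 (E)-3-[2,4-bis(methoxymethoxy)phenyl]-1-[6-methoxy-2,4-bis(methoxymethoxy)-3-[(2S)-5-methyl-2-(prop-1-en-2-yl)hex-4-en-1-yl]phenyl]prop-2-en-1-one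
Product: 32 (E)-1-[2,4-dihydroxy-6-methoxy-3-[(2S)-5-methyl-2-(prop-1-en-2-yl)hex-4-en-1-yl]phenyl]-3-(2,4-dihydroxyphenyl)prop-2-en-1-one (CNP0152102.3)
Conditions: 3 M aq. HCl/MeOH (1:5), rt → 40 °C, monitored and stopped at full acetal loss
Reagents that add atoms: none
Why: Acid-catalysed transacetalisation to methanol removes the four methoxymethyl ethers under conditions mild enough that protonation of the side-chain alkenes and chalcone-to-flavanone cyclisation should not compete.

**Compound list**

1 | 5-methoxyresorcinol (5-methoxybenzene-1,3-diol) | COc1cc(O)cc(O)c1 | starting material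
2 | 3-methoxy-5-(methoxymethoxy)phenol | COCOc1cc(OC)cc(O)c1 | intermediate
3 | 3-methoxy-5-(methoxymethoxy)phenyl N-isopropylcarbamate | COCOc1cc(OC)cc(OC(=O)NC(C)C)c1 | intermediate
4 | 3-methoxy-5-(methoxymethoxy)phenyl N-(tert-butyldimethylsilyl)-N-isopropylcarbamate | COCOc1cc(OC)cc(OC(=O)N(C(C)C)[Si](C)(C)C(C)(C)C)c1 | intermediate
5 | 2-lithio derivative of 4 (lithium on the ring carbon between the carbamate oxygen and the methoxymethoxy group) | COCOc1cc(OC)cc(OC(=O)N(C(C)C)[Si](C)(C)C(C)(C)C)c1[Li] | intermediate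
6 | 5-methoxy-3-(methoxymethoxy)-2-(trimethylsilyl)phenyl N-(tert-butyldimethylsilyl)-N-isopropylcarbamate | COCOc1cc(OC)cc(OC(=O)N(C(C)C)[Si](C)(C)C(C)(C)C)c1[Si](C)(C)C | intermediate
7 | 5-methoxy-3-(methoxymethoxy)-2-(trimethylsilyl)phenyl N-isopropylcarbamate | COCOc1cc(OC)cc(OC(=O)NC(C)C)c1[Si](C)(C)C | intermediate
8 | 5-methoxy-3-(methoxymethoxy)-2-(trimethylsilyl)phenol, present as its DBU-H+ phenoxide | COCOc1cc(OC)cc(O)c1[Si](C)(C)C | intermediate
9 | 5-methoxy-3-(methoxymethoxy)-2-(trimethylsilyl)phenyl trifluoromethanesulfonate | COCOc1cc(OC)cc(OS(=O)(=O)C(F)(F)F)c1[Si](C)(C)C | intermediate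
10 | 3-methylbut-2-enoic acid | CC(C)=CC(=O)O | starting material
11 | (R)-4-benzyloxazolidin-2-one | O=C1N[C@H](Cc2ccccc2)CO1 | starting material
12 | 3-methylbut-2-enoic pivalic anhydride | CC(C)=CC(=O)OC(=O)C(C)(C)C | intermediate
13 | (R)-4-benzyl-3-(3-methylbut-2-enoyl)oxazolidin-2-one | CC(C)=CC(=O)N1[C@H](Cc2ccccc2)COC1=O | intermediate
14 | prenyl bromide (1-bromo-3-methylbut-2-ene) | CC(C)=CCBr | starting material
15 | sodium (1Z)-1-[(4R)-4-benzyl-2-oxooxazolidin-3-yl]-3-methylbuta-1,3-dien-1-olate | C=C(C)/C=C(\[O-])N1[C@H](Cc2ccccc2)COC1=O.[Na+] | intermediate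
16 | (R)-4-benzyl-3-[(2R)-5-methyl-2-(prop-1-en-2-yl)hex-4-enoyl]oxazolidin-2-one | C=C(C)[C@@H](CC=C(C)C)C(=O)N1[C@H](Cc2ccccc2)COC1=O | intermediate
17 | lithium (2R)-5-methyl-2-(prop-1-en-2-yl)hex-4-eneperoxoate | C=C(C)[C@@H](CC=C(C)C)C(=O)O[O-].[Li+] | intermediate
18 | (R)-lavandulic acid, (2R)-5-methyl-2-(prop-1-en-2-yl)hex-4-enoic acid | C=C(C)[C@@H](CC=C(C)C)C(=O)O | intermediate
19 | cesium (2R)-5-methyl-2-(prop-1-en-2-yl)hex-4-enoate | C=C(C)[C@@H](CC=C(C)C)C(=O)[O-].[Cs+] | intermediate
20 | 5-methoxy-3-(methoxymethoxy)benzyne (1,2-didehydrobenzene with OMOM on C3 and OMe on C5) | COCOC1=CC(OC)=CC#C1 | intermediate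
21 | [2-cesio-5-methoxy-3-(methoxymethoxy)phenyl] (2R)-5-methyl-2-(prop-1-en-2-yl)hex-4-enoate | C=C(C)[C@@H](CC=C(C)C)C(=O)Oc1cc(OC)cc(OCOC)c1[Cs] | intermediate
22 | (2R)-1-[2-hydroxy-4-methoxy-6-(methoxymethoxy)phenyl]-5-methyl-2-(prop-1-en-2-yl)hex-4-en-1-one | C=C(C)[C@@H](CC=C(C)C)C(=O)c1c(O)cc(OC)cc1OCOC | intermediate
23 | ethyl [3-methoxy-5-(methoxymethoxy)-2-[(2R)-5-methyl-2-(prop-1-en-2-yl)hex-4-enoyl]phenyl] carbonate | C=C(C)[C@@H](CC=C(C)C)C(=O)c1c(OC(=O)OCC)cc(OC)cc1OCOC | intermediate
24 | 3-methoxy-5-(methoxymethoxy)-6-[(2S)-5-methyl-2-(prop-1-en-2-yl)hex-4-en-1-ylidene]cyclohexa-2,4-dien-1-one (ortho-quinone methide, exocyclic alkene geometry open) | C=C(C)[C@@H](CC=C(C)C)C=C1C(=O)C=C(OC)C=C1OCOC | intermediate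
25 | 5-methoxy-3-(methoxymethoxy)-2-[(2S)-5-methyl-2-(prop-1-en-2-yl)hex-4-en-1-yl]phenol | C=C(C)[C@@H](CC=C(C)C)Cc1c(O)cc(OC)cc1OCOC | intermediate
26 | 5-methoxy-1,3-bis(methoxymethoxy)-2-[(2S)-5-methyl-2-(prop-1-en-2-yl)hex-4-en-1-yl]benzene | C=C(C)[C@@H](CC=C(C)C)Cc1c(OCOC)cc(OC)cc1OCOC | intermediate
27 | 2,4-dihydroxybenzaldehyde | O=Cc1ccc(O)cc1O | starting material
28 | 2,4-bis(methoxymethoxy)benzaldehyde | COCOc1ccc(C=O)c(OCOC)c1 | intermediate
29 | (E)-3-[2,4-bis(methoxymethoxy)phenyl]-N-methoxy-N-methylprop-2-enamide | COCOc1ccc(/C=C/C(=O)N(C)OC)c(OCOC)c1 | intermediate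
30 | [6-methoxy-2,4-bis(methoxymethoxy)-3-[(2S)-5-methyl-2-(prop-1-en-2-yl)hex-4-en-1-yl]phenyl]lithium | C=C(C)[C@@H](CC=C(C)C)Cc1c(OCOC)cc(OC)c([Li])c1OCOC | intermediate
31 | (E)-3-[2,4-bis(methoxymethoxy)phenyl]-1-[6-methoxy-2,4-bis(methoxymethoxy)-3-[(2S)-5-methyl-2-(prop-1-en-2-yl)hex-4-en-1-yl]phenyl]prop-2-en-1-one | C=C(C)[C@@H](CC=C(C)C)Cc1c(OCOC)cc(OC)c(C(=O)/C=C/c2ccc(OCOC)cc2OCOC)c1OCOC | intermediate
32 | (E)-1-[2,4-dihydroxy-6-methoxy-3-[(2S)-5-methyl-2-(prop-1-en-2-yl)hex-4-en-1-yl]phenyl]-3-(2,4-dihydroxyphenyl)prop-2-en-1-one (CNP0152102.3) | C=C(C)[C@@H](CC=C(C)C)Cc1c(O)cc(OC)c(C(=O)/C=C/c2ccc(O)cc2O)c1O | target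

**Step count and risks**

Total step count: 14 (steps 1–4 aryne precursor, 5–7 acid, 8 key step, 9–10 and 13–14 endgame, 11–12 amide).
Longest linear sequence: 9 steps (1, 2, 3, 4, 8, 9, 10, 13, 14) from 5-methoxyresorcinol.

Steps most likely to fail:

Step 8. The aryl anion may be protonated before the acyl shift, so that the reaction stops at O-arylation. The α-hydrogen may be removed by the aryl anion or by fluoride, eroding the configuration or moving the alkene into conjugation. The aryne may also be consumed by an ene reaction with the side-chain alkenes. The fallback reaches the same ketone by directed metalation; it sets out from 1 and 18 and returns at 22. Compound 1 is treated with NaH and excess chloromethyl methyl ether to give 1-methoxy-3,5-bis(methoxymethoxy)benzene F1, which n-BuLi in THF at 0 °C should lithiate between the two acetal oxygens to give [4-methoxy-2,6-bis(methoxymethoxy)phenyl]lithium F2. Acid 18 is coupled with N,O-dimethylhydroxylamine hydrochloride (EDC·HCl, HOBt, N-methylmorpholine, CH2Cl2, 0 °C) to give (2R)-N-methoxy-N,5-dimethyl-2-(prop-1-en-2-yl)hex-4-enamide F3. Addition of F2 to F3 at −78 °C (Weinreb ketone synthesis) should give (2R)-1-[4-methoxy-2,6-bis(methoxymethoxy)phenyl]-5-methyl-2-(prop-1-en-2-yl)hex-4-en-1-one F4. Brief exposure to dilute HCl in MeOH at 0 °C, stopped after loss of one acetal (the second is slowed once the freed phenol hydrogen-bonds to the carbonyl), returns 22.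

Step 9. Hydride addition to the doubly ortho-substituted carbonyl may be slower than enolisation of carbonate 23, and the quinone methide may tautomerise to a styrene before it is reduced; either process would scramble the stereocentre. The fallback replaces the hydride/quinone methide pathway by a radical deoxygenation; it sets out from 22 and returns at 26, so step 10 is bypassed. LiAlH4 in THF at −40 °C reduces 22, whose deprotonated phenol keeps the ketone from enolising, to 2-[(2R)-1-hydroxy-5-methyl-2-(prop-1-en-2-yl)hex-4-en-1-yl]-5-methoxy-3-(methoxymethoxy)phenol F5 (both carbinol epimers). The phenol alone is alkylated with chloromethyl methyl ether and K2CO3 in acetone to give (2R)-1-[4-methoxy-2,6-bis(methoxymethoxy)phenyl]-5-methyl-2-(prop-1-en-2-yl)hex-4-en-1-ol F6. NaH, CS2 and then MeI in THF give O-[(2R)-1-[4-methoxy-2,6-bis(methoxymethoxy)phenyl]-5-methyl-2-(prop-1-en-2-yl)hex-4-en-1-yl] S-methyl carbonodithioate F7. Bu3SnH with AIBN in toluene at 80 °C (Barton–McCombie deoxygenation) should replace the benzylic C–O bond by C–H and give 26; the benzylic radical has only three- or four-membered cyclisation modes open and the stereocentre is not involved.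

Step 3. Lithiation may also occur at the carbon between the carbamate and the methoxy group, and the silyl triflate used for N-silylation may attack the aryl acetal. The fallback installs silicon on a symmetrical substrate that carries no acetal; it sets out from 1 and returns at 7. Compound 1 and isopropyl isocyanate (2.5 equiv, Et3N catalyst) give 5-methoxy-1,3-phenylene bis(N-isopropylcarbamate) F8. TBSOTf and TMEDA (2.2 equiv each) give 5-methoxy-1,3-phenylene bis[N-(tert-butyldimethylsilyl)-N-isopropylcarbamate] F9. n-BuLi/TMEDA at −78 °C should lithiate the only carbon flanked by two carbamates to give the 2-lithio derivative F10, chlorotrimethylsilane gives the 2-trimethylsilyl bis(N-silyl) compound F11, and aqueous work-up gives 5-methoxy-2-(trimethylsilyl)-1,3-phenylene bis(N-isopropylcarbamate) F12. One carbamate is removed with DBU and Et2NH (1 equiv) in MeCN; the phenoxide formed should slow loss of the second one, giving 3-hydroxy-5-methoxy-2-(trimethylsilyl)phenyl N-isopropylcarbamate F13. Alkylation with chloromethyl methyl ether and i-Pr2NEt in CH2Cl2 gives 7.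

Further compounds
F1 | step 8 | 1-methoxy-3,5-bis(methoxymethoxy)benzene | COCOc1cc(OC)cc(OCOC)c1
F2 | step 8 | [4-methoxy-2,6-bis(methoxymethoxy)phenyl]lithium | COCOc1cc(OC)cc(OCOC)c1[Li]
F3 | step 8 | (2R)-N-methoxy-N,5-dimethyl-2-(prop-1-en-2-yl)hex-4-enamide | C=C(C)[C@@H](CC=C(C)C)C(=O)N(C)OC
F4 | step 8 | (2R)-1-[4-methoxy-2,6-bis(methoxymethoxy)phenyl]-5-methyl-2-(prop-1-en-2-yl)hex-4-en-1-one | C=C(C)[C@@H](CC=C(C)C)C(=O)c1c(OCOC)cc(OC)cc1OCOC
F5 | step 9 | 2-[(2R)-1-hydroxy-5-methyl-2-(prop-1-en-2-yl)hex-4-en-1-yl]-5-methoxy-3-(methoxymethoxy)phenol | C=C(C)[C@@H](CC=C(C)C)C(O)c1c(O)cc(OC)cc1OCOC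
F6 | step 9 | (2R)-1-[4-methoxy-2,6-bis(methoxymethoxy)phenyl]-5-methyl-2-(prop-1-en-2-yl)hex-4-en-1-ol | C=C(C)[C@@H](CC=C(C)C)C(O)c1c(OCOC)cc(OC)cc1OCOC
F7 | step 9 | O-[(2R)-1-[4-methoxy-2,6-bis(methoxymethoxy)phenyl]-5-methyl-2-(prop-1-en-2-yl)hex-4-en-1-yl] S-methyl carbonodithioate | C=C(C)[C@@H](CC=C(C)C)C(OC(=S)SC)c1c(OCOC)cc(OC)cc1OCOC
F8 | step 3 | 5-methoxy-1,3-phenylene bis(N-isopropylcarbamate) | COc1cc(OC(=O)NC(C)C)cc(OC(=O)NC(C)C)c1
F9 | step 3 | 5-methoxy-1,3-phenylene bis[N-(tert-butyldimethylsilyl)-N-isopropylcarbamate] | COc1cc(OC(=O)N(C(C)C)[Si](C)(C)C(C)(C)C)cc(OC(=O)N(C(C)C)[Si](C)(C)C(C)(C)C)c1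
F10 | step 3 | 2-lithio-5-methoxy-1,3-phenylene bis[N-(tert-butyldimethylsilyl)-N-isopropylcarbamate] | COc1cc(OC(=O)N(C(C)C)[Si](C)(C)C(C)(C)C)c([Li])c(OC(=O)N(C(C)C)[Si](C)(C)C(C)(C)C)c1
F11 | step 3 | 5-methoxy-2-(trimethylsilyl)-1,3-phenylene bis[N-(tert-butyldimethylsilyl)-N-isopropylcarbamate] | COc1cc(OC(=O)N(C(C)C)[Si](C)(C)C(C)(C)C)c([Si](C)(C)C)c(OC(=O)N(C(C)C)[Si](C)(C)C(C)(C)C)c1
F12 | step 3 | 5-methoxy-2-(trimethylsilyl)-1,3-phenylene bis(N-isopropylcarbamate) | COc1cc(OC(=O)NC(C)C)c([Si](C)(C)C)c(OC(=O)NC(C)C)c1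
F13 | step 3 | 3-hydroxy-5-methoxy-2-(trimethylsilyl)phenyl N-isopropylcarbamate | COc1cc(O)c([Si](C)(C)C)c(OC(=O)NC(C)C)c1
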